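## Retrosynthetic overview

1. The target comes from a 7-oxo tetracycle (cyclobuta[a]indene numbering). The C7 ketone is removed last through the neighbouring phenol (carbonate, borohydride, ortho-quinone methide), together with the catechol acetates. The prenyl group enters just before, by Stille coupling at a C3 bromide.
2. Key disconnection: the cyclopentenone bond C2a–C7a (intramolecular aldol condensation of a 2-acetylbenzaldehyde to an indenone) and the cyclobutane bonds C1–C7a and C2–C2a (crossed [2+2] of that indenone with a β,β-dimethylstyrene) are made in one flask.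
3. The peri-hydroxy ketone of the indenone chelates a chiral scandium–PyBox Lewis acid, which sets all three stereocentres in that operation.
4. Partners: 2-acetyl-6-bromo-3-hydroxy-5-methoxybenzaldehyde (from 2-bromo-3,5-dimethoxybenzaldehyde by Stille acetylation, bromination and chelation-controlled mono-demethylation) and 4-(2-methylprop-1-enyl)catechol diacetate (from 3,4-dihydroxybenzaldehyde by Wittig reaction and acetylation).
5. Ring order: both benzene rings are bought; the five-membered ring forms first and the four-membered ring second, in the same operation.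

Whichever tBu-PyBox antipode gives the enantiomer drawn in the key step is the one used; the first run shows the sense of induction.

## Route

**Step 1**
Reactants: 1 3,4-dihydroxybenzaldehyde
Product: 3 4-(2-methylprop-1-en-1-yl)-1,2-phenylene diacetate, via catechol styrene 2 (not isolated)
Conditions: iPrPPh3I (1.5 equiv), KOtBu (3.6 equiv), THF, 0 °C to 60 °C; then Ac2O (4 equiv), 0 °C to rt
Reagents that add atoms: isopropyltriphenylphosphonium iodide, CC(C)[P+](c1ccccc1)(c1ccccc1)c1ccccc1.[I-]; acetic anhydride, CC(=O)OC(C)=O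
Why: Wittig olefination of the aldehyde as its bis-phenoxide with excess non-stabilised ylide gives the trisubstituted styrene (no E/Z issue, the new alkene carbon carries two methyl groups), and acetylating the phenoxides in the flask masks the catechol so that it can neither bind the Lewis acid nor quench the sensitiser in step 5; no stereocentre is formed.

**Step 2**
Reactants: 4 2-bromo-3,5-dimethoxybenzaldehyde
Product: 6 2-acetyl-3,5-dimethoxybenzaldehyde, via enol ether 5 (not isolated)
Conditions: tributyl(1-ethoxyethenyl)stannane (1.2 equiv), PdCl2(PPh3)2 (5 mol%), toluene, 100 °C; then 1 M HCl, THF, rt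
Reagents that add atoms: tributyl(1-ethoxyethenyl)stannane, CCCC[Sn](CCCC)(CCCC)C(=C)OCC; water, O
Why: Stille coupling (oxidative addition is eased by the ortho formyl group) installs a masked acetyl group, and mild acid hydrolysis of the enol ether unveils the methyl ketone; no stereocentre is formed.

**Step 3**
Reactants: 6 2-acetyl-3,5-dimethoxybenzaldehyde
Product: 7 2-acetyl-6-bromo-3,5-dimethoxybenzaldehyde
Conditions: NBS (1.05 equiv), MeCN, 0 °C to rt
Reagents that add atoms: N-bromosuccinimide, O=C1CCC(=O)N1Br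
Why: electrophilic aromatic bromination goes to C6, which is para to one methoxy group and ortho to the other and is less crowded than C4 between the two methoxy groups (the same preference that leads to 2,6-dibromination of 3,5-dimethoxybenzaldehyde); no stereocentre is formed.

**Step 4**
Reactants: 7 2-acetyl-6-bromo-3,5-dimethoxybenzaldehyde
Product: 8 2-acetyl-6-bromo-3-hydroxy-5-methoxybenzaldehyde
Conditions: BCl3 (2.5 equiv), CH2Cl2, −78 °C to 0 °C; H2O
Reagents that add atoms: none
Why: chelation-controlled Lewis acid ether cleavage: boron bridges the acetyl oxygen and the ortho methoxy oxygen, so only that methyl group is removed (the other methoxy group has no carbonyl neighbour), which tells the two oxygens of ring A apart; no stereocentre is formed.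

**Step 5**
Reactants: 8 2-acetyl-6-bromo-3-hydroxy-5-methoxybenzaldehyde; 3 4-(2-methylprop-1-en-1-yl)-1,2-phenylene diacetate
Product: 11 4-[(2S,2aS,7aS)-3-bromo-6-hydroxy-4-methoxy-1,1-dimethyl-7-oxo-2,2a,7,7a-tetrahydro-1H-cyclobuta[a]inden-2-yl]-1,2-phenylene diacetate, via aldol 9 (not isolated), via bromoindenone 10 (not isolated)
Conditions: Sc(OTf)3 (10 mol%), tBu-PyBox (15 mol%, enantiomer chosen for the configuration of 11), 4 Å MS, degassed iPrOAc/MeCN 3:1, 40 °C, dark; then 3 (3 equiv), Ru(bpy)3(PF6)2 (2.5 mol%), blue LEDs, 20 °C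
Reagents that add atoms: none
Why: Proposed new method: the Sc(OTf)3/PyBox Lewis acid (helped by the trace of TfOH it releases on binding the phenol) first drives the intramolecular aldol addition of the acetyl enol to the neighbouring formyl group and the dehydration of aldol 9, so the sensitive indenone 10 is formed already chelated through its peri-hydroxy ketone to the chiral scandium centre; chelation lowers its triplet energy so that Ru(bpy)3(PF6)2 sensitises only the bound enone, whose triplet adds through C2 to the CMe2 carbon of 3 to give a doubly benzylic 1,4-biradical that closes on the enone face left open by the tert-butyl groups of the ligand, giving the cis ring fusion (forced by the five-membered ring), the aryl group exo and trans to the ring A bond at C2a, and the 2S,2aS,7aS configuration; the closest known reaction types are the chiral Lewis acid-catalysed, triplet-sensitised crossed [2+2] photocycloaddition of 2'-hydroxychalcones with styrenes and the acid-catalysed aldol cyclodehydration of 2-acylbenzaldehydes to indenones.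

**Step 6**
Reactants: 11 4-[(2S,2aS,7aS)-3-bromo-6-hydroxy-4-methoxy-1,1-dimethyl-7-oxo-2,2a,7,7a-tetrahydro-1H-cyclobuta[a]inden-2-yl]-1,2-phenylene diacetate
Product: 12 4-[(2S,2aS,7aS)-6-hydroxy-4-methoxy-1,1-dimethyl-3-(3-methylbut-2-en-1-yl)-7-oxo-2,2a,7,7a-tetrahydro-1H-cyclobuta[a]inden-2-yl]-1,2-phenylene diacetate
Conditions: tributyl(3-methylbut-2-en-1-yl)stannane (1.5 equiv), Pd[P(t-Bu)3]2 (5 mol%), DMF, 80 °C
Reagents that add atoms: tributyl(3-methylbut-2-en-1-yl)stannane, CCCC[Sn](CCCC)(CCCC)CC=C(C)C
Why: Stille cross-coupling transfers the allyl group at its tin-bearing carbon, giving the linear prenyl arene, and the neutral conditions leave the acetates, the enolisable ketone and the three stereocentres untouched; the prenyl group is added only now because an ortho-prenyl benzaldehyde would undergo a carbonyl-ene cyclisation under the Lewis acid of step 5.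

**Step 7**
Reactants: 12 4-[(2S,2aS,7aS)-6-hydroxy-4-methoxy-1,1-dimethyl-3-(3-methylbut-2-en-1-yl)-7-oxo-2,2a,7,7a-tetrahydro-1H-cyclobuta[a]inden-2-yl]-1,2-phenylene diacetate
Product: 16 4-[(2S,2aR,7aS)-6-hydroxy-4-methoxy-1,1-dimethyl-3-(3-methylbut-2-en-1-yl)-2,2a,7,7a-tetrahydro-1H-cyclobuta[a]inden-2-yl]benzene-1,2-diol, via carbonate 13 (not isolated), via quinone methide 14 (not isolated), via diacetate 15 (not isolated)
Conditions: ClCO2Et (1.2 equiv), Et3N, THF, 0 °C; then NaBH4 (6 equiv), H2O, 0 °C to rt; then K2CO3 (0.3 equiv), MeOH, Ar, rt; aq NH4Cl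
Reagents that add atoms: none
Why: reductive deoxygenation of an ortho-hydroxyaryl ketone: the phenol is O-acylated to carbonate 13, NaBH4 reduces the ketone, the ethoxycarbonyl group shifts to the new benzylic alkoxide and is expelled by the phenoxide to give ortho-quinone methide 14, which takes up hydride at C7 to give 15, and carbonate-catalysed methanolysis then frees the catechol; the alkene, the methyl ether and the three stereocentres are not touched (the C2a descriptor changes from S to R only because the CIP priorities change when C7 loses its oxygen).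

## Compound list

1 | 3,4-dihydroxybenzaldehyde | O=Cc1ccc(O)c(O)c1 | starting material
2 | 4-(2-methylprop-1-en-1-yl)benzene-1,2-diol (formed as its dipotassium salt, not isolated) | CC(C)=Cc1ccc(O)c(O)c1 | intermediate
3 | 4-(2-methylprop-1-en-1-yl)-1,2-phenylene diacetate | CC(C)=Cc1ccc(OC(C)=O)c(OC(C)=O)c1 | intermediate
4 | 2-bromo-3,5-dimethoxybenzaldehyde | COc1cc(OC)c(Br)c(C=O)c1 | starting material
5 | 2-(1-ethoxyethenyl)-3,5-dimethoxybenzaldehyde (not isolated) | CCOC(=C)c1c(OC)cc(OC)cc1C=O | intermediate
6 | 2-acetyl-3,5-dimethoxybenzaldehyde | CC(=O)c1c(OC)cc(OC)cc1C=O | intermediate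
7 | 2-acetyl-6-bromo-3,5-dimethoxybenzaldehyde | CC(=O)c1c(OC)cc(OC)c(Br)c1C=O | intermediate
8 | 2-acetyl-6-bromo-3-hydroxy-5-methoxybenzaldehyde | CC(=O)c1c(O)cc(OC)c(Br)c1C=O | intermediate
9 | 4-bromo-3,7-dihydroxy-5-methoxy-2,3-dihydro-1H-inden-1-one (racemic at C3, not isolated) | O=C1CC(O)c2c1c(O)cc(OC)c2Br | intermediate
10 | 4-bromo-7-hydroxy-5-methoxy-1H-inden-1-one (achiral, not isolated) | O=C1C=Cc2c1c(O)cc(OC)c2Br | intermediate
11 | 4-[(2S,2aS,7aS)-3-bromo-6-hydroxy-4-methoxy-1,1-dimethyl-7-oxo-2,2a,7,7a-tetrahydro-1H-cyclobuta[a]inden-2-yl]-1,2-phenylene diacetate | COc1cc(O)c2c(c1Br)[C@@H]1[C@H](C2=O)C(C)(C)[C@H]1c1ccc(OC(C)=O)c(OC(C)=O)c1 | intermediate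
12 | 4-[(2S,2aS,7aS)-6-hydroxy-4-methoxy-1,1-dimethyl-3-(3-methylbut-2-en-1-yl)-7-oxo-2,2a,7,7a-tetrahydro-1H-cyclobuta[a]inden-2-yl]-1,2-phenylene diacetate | COc1cc(O)c2c(c1CC=C(C)C)[C@@H]1[C@H](C2=O)C(C)(C)[C@H]1c1ccc(OC(C)=O)c(OC(C)=O)c1 | intermediate
13 | ethyl (2S,2aS,7aS)-2-(3,4-diacetoxyphenyl)-4-methoxy-1,1-dimethyl-3-(3-methylbut-2-en-1-yl)-7-oxo-2,2a,7,7a-tetrahydro-1H-cyclobuta[a]inden-6-yl carbonate (not isolated) | COc1cc(OC(=O)OCC)c2c(c1CC=C(C)C)[C@@H]1[C@H](C2=O)C(C)(C)[C@H]1c1ccc(OC(C)=O)c(OC(C)=O)c1 | intermediate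
14 | 4-[(2S,2aR,7aS)-4-methoxy-1,1-dimethyl-3-(3-methylbut-2-en-1-yl)-6-oxo-2,2a,6,7a-tetrahydro-1H-cyclobuta[a]inden-2-yl]-1,2-phenylene diacetate (ortho-quinone methide, C6a=C7 double bond, not isolated) | COC1=CC(=O)C2C(=C1CC=C(C)C)[C@@H]1[C@H](C=2)C(C)(C)[C@H]1c1ccc(OC(C)=O)c(OC(C)=O)c1 | intermediate
15 | 4-[(2S,2aR,7aS)-6-hydroxy-4-methoxy-1,1-dimethyl-3-(3-methylbut-2-en-1-yl)-2,2a,7,7a-tetrahydro-1H-cyclobuta[a]inden-2-yl]-1,2-phenylene diacetate (not isolated) | COc1cc(O)c2c(c1CC=C(C)C)[C@@H]1[C@H](C2)C(C)(C)[C@H]1c1ccc(OC(C)=O)c(OC(C)=O)c1 | intermediate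
16 | 4-[(2S,2aR,7aS)-6-hydroxy-4-methoxy-1,1-dimethyl-3-(3-methylbut-2-en-1-yl)-2,2a,7,7a-tetrahydro-1H-cyclobuta[a]inden-2-yl]benzene-1,2-diol (CNP0236667.1) | COc1cc(O)c2c(c1CC=C(C)C)[C@@H]1[C@H](C2)C(C)(C)[C@H]1c1ccc(O)c(O)c1 | target

## Step count and risks

Total step count: 7. Longest linear sequence: 6 steps (4 to 16, steps 2 to 7).

The three steps most likely to fail are steps 5, 7 and 6.

**Step 5 (one-pot cyclodehydration and enantioselective photocycloaddition).** The in-flask indenone formation or the face selectivity of the scandium complex may fall short. The fallback sets the stereochemistry by resolution instead of catalysis and sets out from 8 and 3. The same one-pot sequence is run with ligand-free Sc(OTf)3 (plus 5 mol% TsOH for the cyclodehydration if needed) and Ru(bpy)3(PF6)2, which gives the racemic adduct F1. Its free phenol is acylated with (1R,2S,5R)-menthyl chloroformate and Et3N, and the two diastereomeric carbonates are separated by crystallisation or chromatography into the (2S,2aS,7aS) menthyl carbonate F2 and the (2R,2aR,7aR) menthyl carbonate F3, which is set aside. F2 is prenylated under the Stille conditions of step 6 to give the prenylated menthyl carbonate F4. NaBH4 in wet THF then reduces F4 exactly as it would carbonate 13, the resolving group serving as the activating group. This comes back to the route at 15, which is methanolysed to 16 as in step 7.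

**Step 7 (deoxygenation through the ortho-quinone methide).** The strained quinone methide may isomerise or the acetates may interfere. The fallback removes the ketone through a diazene instead and sets out from 12. Condensation with TsNHNH2 (MeOH, cat. AcOH, 50 °C) gives the tosylhydrazone F5. Catecholborane (CHCl3, 0 °C) followed by NaOAc·3H2O at reflux reduces the C=N bond and expels sulfinate and N2. This comes back to the route at 15, and K2CO3 in MeOH then gives 16.

**Step 6 (Stille prenylation of a hindered, electron-rich bromide).** The coupling may be slow or give the branched 1,1-dimethylallyl isomer. The fallback builds the side chain in two stages and sets out from 11. Stille coupling with allyltributylstannane (same catalyst) gives the allyl arene F6. Cross-metathesis with 2-methylbut-2-ene (solvent; second-generation Grubbs catalyst, (H2IMes)(PCy3)Cl2Ru=CHPh, 40 °C) turns the allyl group into the prenyl group and comes back to the route at 12.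

## Further compounds

F1 | step 5 | racemic adduct, 1:1 mixture of 11 and its (2R,2aR,7aR) enantiomer | COc1cc(O)c2c(c1Br)[C@@H]1[C@H](C2=O)C(C)(C)[C@H]1c1ccc(OC(C)=O)c(OC(C)=O)c1.COc1cc(O)c2c(c1Br)[C@H]1[C@@H](C2=O)C(C)(C)[C@@H]1c1ccc(OC(C)=O)c(OC(C)=O)c1
F2 | step 5 | (1R,2S,5R)-menthyl carbonate of 11 at the C6 phenol, core (2S,2aS,7aS) | COc1cc(OC(=O)O[C@@H]3C[C@H](C)CC[C@H]3C(C)C)c2c(c1Br)[C@@H]1[C@H](C2=O)C(C)(C)[C@H]1c1ccc(OC(C)=O)c(OC(C)=O)c1
F3 | step 5 | (1R,2S,5R)-menthyl carbonate of the enantiomer of 11, core (2R,2aR,7aR) | COc1cc(OC(=O)O[C@@H]3C[C@H](C)CC[C@H]3C(C)C)c2c(c1Br)[C@H]1[C@@H](C2=O)C(C)(C)[C@@H]1c1ccc(OC(C)=O)c(OC(C)=O)c1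
F4 | step 5 | (1R,2S,5R)-menthyl carbonate of 12 at the C6 phenol, core (2S,2aS,7aS) | COc1cc(OC(=O)O[C@@H]3C[C@H](C)CC[C@H]3C(C)C)c2c(c1CC=C(C)C)[C@@H]1[C@H](C2=O)C(C)(C)[C@H]1c1ccc(OC(C)=O)c(OC(C)=O)c1
F5 | step 7 | 4-methylbenzenesulfonylhydrazone of 12 at C7, core (2S,2aS,7aS) | COc1cc(O)c2c(c1CC=C(C)C)[C@@H]1[C@H](C2=NNS(=O)(=O)c3ccc(C)cc3)C(C)(C)[C@H]1c1ccc(OC(C)=O)c(OC(C)=O)c1
F6 | step 6 | 4-[(2S,2aS,7aS)-6-hydroxy-4-methoxy-1,1-dimethyl-7-oxo-3-(prop-2-en-1-yl)-2,2a,7,7a-tetrahydro-1H-cyclobuta[a]inden-2-yl]-1,2-phenylene diacetate | COc1cc(O)c2c(c1CC=C)[C@@H]1[C@H](C2=O)C(C)(C)[C@H]1c1ccc(OC(C)=O)c(OC(C)=O)c1
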